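**Retrosynthetic overview**

Tetralin numbering: ring A is the aromatic ring (C4a, C5–C8, C8a), ring B is C1–C4; C1 carries CH3, C4 the chain C11–C16, C6 the CO2Me, C7 and C8 the OH groups. The route rests on the adjacent methines C4 (ring B) and C11: their two hydrogens can be added syn to a (Z)-C4=C11 alkene (C4a cis to C12), which is what syn arylmetalation of a C4≡C11 alkyne from C4a delivers.
1. 21 ⇒ 17: silyl and methyl ethers off; C6–CO2Me by ortho-lithiation beside the C7 methoxy group, held back until the alkyne and the aryl bromide are gone.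
2. 17 ⇒ 16: C4–H and C11–H by ligand-controlled syn hydrogenation of the tetrasubstituted alkene.
3. 16 ⇒ 8 + 14: C4a–C4 and C11–C12 in one palladium cascade that closes ring B (the only ring made; ring A is bought) and attaches the side chain as its alkyl-9-BBN.
4. 8 from 2,3-dimethoxyphenylboronic acid and a crotonate (C1 by rhodium-catalysed conjugate addition); 14 from methyl (R)-3-hydroxy-2-methylpropanoate (C15 from the chiral pool).

Key step: step 10

Assumption: (S)-BINAP is taken to give (R)-3 and (S)-iPr-PHOX to add H2 to the C4=C11 face on the side of the C1 methyl group, by analogy with the usual facial preferences of these catalyst families; if either sense is the opposite, the mirror-image ligand is used.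

**Route**

Step 1
Reactants: 1 2,3-dimethoxyphenylboronic acid; 2 isopropyl (E)-but-2-enoate
Product: 3 isopropyl (R)-3-(2,3-dimethoxyphenyl)butanoate
Conditions: 1 (2.5 equiv), Rh(acac)(C2H4)2 (3 mol %), (S)-BINAP (3.3 mol %), 1,4-dioxane/H2O 10:1, 100 °C
Reagents that add atoms: none
Why: Rhodium-catalysed asymmetric conjugate addition of an arylboronic acid to an (E)-enoate (Hayashi–Miyaura reaction), in which the BINAP-bound aryl–rhodium species inserts one enantioface of the crotonate and water releases the ester, so that the ligand should set C1 as (R).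

Step 2
Reactants: 3 isopropyl (R)-3-(2,3-dimethoxyphenyl)butanoate
Product: 4 (R)-3-(2,3-dimethoxyphenyl)butan-1-ol
Conditions: LiAlH4, THF, 0 °C → rt
Reagents that add atoms: none
Why: Hydride reduction of the ester to the primary alcohol; the aryl ethers are inert and the stereocentre, β to the carbonyl, cannot epimerise.

Step 3
Reactants: 4 (R)-3-(2,3-dimethoxyphenyl)butan-1-ol
Product: 5 (R)-3-(6-bromo-2,3-dimethoxyphenyl)butan-1-ol
Conditions: NBS (1.05 equiv), MeCN, 0 °C → rt, dark
Reagents that add atoms: N-bromosuccinimide, O=C1CCC(=O)N1Br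
Why: Electrophilic aromatic bromination, in which the future C7 methoxy group, coplanar with the ring and unhindered on one side, should direct to its para position (the future C4a) while the flanked, twisted C8 methoxy group directs only weakly, as in the bromination of other 3-substituted veratroles.

Step 4
Reactants: 5 (R)-3-(6-bromo-2,3-dimethoxyphenyl)butan-1-ol
Product: 6 (R)-1-bromo-2-(4-iodobutan-2-yl)-3,4-dimethoxybenzene
Conditions: I2, PPh3, imidazole, CH2Cl2, 0 °C → rt
Reagents that add atoms: iodine, II
Why: Appel-type iodination of a primary alcohol through the alkoxyphosphonium iodide, neutral conditions that leave the aryl bromide, the ethers and C1 untouched.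

Step 5
Reactants: 6 (R)-1-bromo-2-(4-iodobutan-2-yl)-3,4-dimethoxybenzene; 7 1-propynyllithium
Product: 8 (R)-1-bromo-2-(hept-5-yn-2-yl)-3,4-dimethoxybenzene
Conditions: 7 (1.5 equiv), THF/DMPU 4:1, −78 °C → rt
Reagents that add atoms: none
Why: SN2 alkylation of an alkynyllithium by an unhindered primary iodide in a dipolar cosolvent; an acetylide does not exchange with the aryl bromide or deprotonate the benzylic C1–H.

Step 6
Reactants: 9 methyl (R)-3-hydroxy-2-methylpropanoate
Product: 10 methyl (R)-3-[(tert-butyldiphenylsilyl)oxy]-2-methylpropanoate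
Conditions: TBDPSCl, imidazole, DMF, rt
Reagents that add atoms: tert-butyl(chloro)diphenylsilane, CC(C)(C)[Si](Cl)(c1ccccc1)c1ccccc1
Why: Silylation of the primary alcohol; the TBDPS ether is chosen because it should survive organolithium base and BBr3 at low temperature later on.

Step 7
Reactants: 10 methyl (R)-3-[(tert-butyldiphenylsilyl)oxy]-2-methylpropanoate
Product: 11 (S)-3-[(tert-butyldiphenylsilyl)oxy]-2-methylpropan-1-ol
Conditions: i-Bu2AlH (2.2 equiv), CH2Cl2, −78 → 0 °C
Reagents that add atoms: none
Why: Ester reduction to the primary alcohol with an aluminium hydride at low temperature, under which the α-stereocentre does not enolise (the descriptor changes by CIP priority only).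

Step 8
Reactants: 11 (S)-3-[(tert-butyldiphenylsilyl)oxy]-2-methylpropan-1-ol
Product: 12 (R)-3-[(tert-butyldiphenylsilyl)oxy]-2-methylpropyl 4-methylbenzenesulfonate
Conditions: TsCl, Et3N, DMAP (cat.), CH2Cl2, 0 °C → rt
Reagents that add atoms: 4-methylbenzenesulfonyl chloride, Cc1ccc(cc1)S(=O)(=O)Cl
Why: Sulfonylation of a primary alcohol, which activates C14 for substitution without touching C15.

Step 9
Reactants: 12 (R)-3-[(tert-butyldiphenylsilyl)oxy]-2-methylpropyl 4-methylbenzenesulfonate; 13 vinylmagnesium bromide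
Product: 14 (S)-tert-butyl[(2-methylpent-4-en-1-yl)oxy]diphenylsilane
Conditions: 13 (3 equiv), CuI (20 mol %), THF, −30 → 0 °C
Reagents that add atoms: none
Why: Copper-catalysed cross-coupling of a primary alkyl tosylate with a Grignard reagent, which forms C13–C14 one carbon away from the C15 stereocentre and leaves the silyl ether intact.

Step 10
Reactants: 8 (R)-1-bromo-2-(hept-5-yn-2-yl)-3,4-dimethoxybenzene; 14 (S)-tert-butyl[(2-methylpent-4-en-1-yl)oxy]diphenylsilane
Product: 16 tert-butyl{[(2S,6Z)-6-[(4R)-5,6-dimethoxy-4-methyl-3,4-dihydronaphthalen-1(2H)-ylidene]-2-methylheptyl]oxy}diphenylsilane, via alkylborane 15 (not isolated)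
Conditions: 14 (1.5 equiv), 9-BBN dimer, THF, 0 °C → rt; this solution added over 2 h to 8, Pd(PPh3)4 (10 mol %), 3 M aq. K3PO4 (3 equiv), dioxane/THF, 70 °C
Reagents that add atoms: none
Why: 9-BBN adds to the terminal alkene of 14 at the less substituted carbon and gives the primary alkylborane 15. Zerovalent palladium then inserts into the C4a–Br bond of 8, the arylpalladium adds syn across the tethered C4≡C11 alkyne, and the alkenylpalladium (which could lose a β-hydride only to an allene) transmetalates with the phosphate-activated borane and reductively eliminates to form C11–C12; the closest known reaction type is the intramolecular alkyne carbopalladation terminated by Suzuki–Miyaura coupling, here in its B-alkyl form. Ring B closes in the 6-exo-dig mode through the C4a–C4 bond, because the 7-endo alternative would put a trans double bond into a seven-membered ring. No stereocentre is formed; the Z geometry (C4a cis to C12, methyl cis to C3) follows from the syn addition and from retention in the coupling. The step needs insertion to come before transmetalation, which the three-carbon tether holding the alkyne beside palladium and the slow addition of 15 should secure, and it needs reductive elimination to beat β-hydride loss from the alkyl group, which the base-accelerated B-alkyl protocol is designed for. The aryl and silyl ethers are inert to aqueous K3PO4 at 70 °C.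

Step 11
Reactants: 16 tert-butyl{[(2S,6Z)-6-[(4R)-5,6-dimethoxy-4-methyl-3,4-dihydronaphthalen-1(2H)-ylidene]-2-methylheptyl]oxy}diphenylsilane
Product: 17 tert-butyl{[(2S,6S)-6-[(1S,4R)-5,6-dimethoxy-4-methyl-1,2,3,4-tetrahydronaphthalen-1-yl]-2-methylheptyl]oxy}diphenylsilane
Conditions: [Ir(cod)((S)-iPr-PHOX)][B(3,5-(CF3)2C6H3)4] (5 mol %), H2 (80 bar), CH2Cl2, rt
Reagents that add atoms: none
Why: Iridium-catalysed asymmetric hydrogenation of an unfunctionalised tetrasubstituted alkene with a cationic phosphino-oxazoline complex, in which both hydrogens reach one face so that the Z geometry fixes C4 relative to C11, while the ligand is relied on to choose the face on the side of the C1 methyl group (giving the 1,4-trans tetralin, 4S,11S) against the modest opposite bias expected from that pseudoaxial methyl.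

Step 12
Reactants: 17 tert-butyl{[(2S,6S)-6-[(1S,4R)-5,6-dimethoxy-4-methyl-1,2,3,4-tetrahydronaphthalen-1-yl]-2-methylheptyl]oxy}diphenylsilane
Product: 19 methyl (5R,8S)-8-[(2S,6S)-7-[(tert-butyldiphenylsilyl)oxy]-6-methylheptan-2-yl]-3,4-dimethoxy-5-methyl-5,6,7,8-tetrahydronaphthalene-2-carboxylate, via aryllithium 18 (not isolated)
Conditions: n-BuLi (3 equiv), TMEDA (3 equiv), Et2O, 0 °C; then cannulated into ClCO2Me (5 equiv), THF, −78 °C
Reagents that add atoms: methyl chloroformate, COC(=O)Cl
Why: Directed ortho-metalation, in which the C7 methoxy group guides the base to C6 (the only ring position ortho to an oxygen), followed by acylation of the aryllithium with a chloroformate under inverse addition; the tertiary benzylic C1–H and C4–H are kinetically too slow to be removed.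

Step 13
Reactants: 19 methyl (5R,8S)-8-[(2S,6S)-7-[(tert-butyldiphenylsilyl)oxy]-6-methylheptan-2-yl]-3,4-dimethoxy-5-methyl-5,6,7,8-tetrahydronaphthalene-2-carboxylate
Product: 20 methyl (5R,8S)-8-[(2S,6S)-7-[(tert-butyldiphenylsilyl)oxy]-6-methylheptan-2-yl]-3,4-dihydroxy-5-methyl-5,6,7,8-tetrahydronaphthalene-2-carboxylate
Conditions: BBr3 (4 equiv), CH2Cl2, −78 → −10 °C; aq. NaHCO3
Reagents that add atoms: none
Why: Lewis-acid cleavage of aryl methyl ethers with BBr3, in which the C7 methoxy group should go first with chelation to the ester carbonyl and the C8 methoxy group follow through the cyclic catechol borate, while at low temperature the methyl ester and the hindered, weakly basic TBDPS ether should be spared.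

Step 14
Reactants: 20 methyl (5R,8S)-8-[(2S,6S)-7-[(tert-butyldiphenylsilyl)oxy]-6-methylheptan-2-yl]-3,4-dihydroxy-5-methyl-5,6,7,8-tetrahydronaphthalene-2-carboxylate
Product: 21 methyl (5R,8S)-3,4-dihydroxy-8-[(2S,6S)-7-hydroxy-6-methylheptan-2-yl]-5-methyl-5,6,7,8-tetrahydronaphthalene-2-carboxylate
Conditions: HF·pyridine, pyridine/THF, 0 °C → rt
Reagents that add atoms: none
Why: Fluoride-induced desilylation under buffered, non-basic conditions that leave the catechol and the methyl ester intact and touch no stereocentre.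

**Compound list**

1 | 2,3-dimethoxyphenylboronic acid | COc1cccc(B(O)O)c1OC | starting material
2 | isopropyl (E)-but-2-enoate | C/C=C/C(=O)OC(C)C | starting material
3 | isopropyl (R)-3-(2,3-dimethoxyphenyl)butanoate | COc1cccc([C@H](C)CC(=O)OC(C)C)c1OC | intermediate
4 | (R)-3-(2,3-dimethoxyphenyl)butan-1-ol | COc1cccc([C@H](C)CCO)c1OC | intermediate
5 | (R)-3-(6-bromo-2,3-dimethoxyphenyl)butan-1-ol | COc1ccc(Br)c([C@H](C)CCO)c1OC | intermediate
6 | (R)-1-bromo-2-(4-iodobutan-2-yl)-3,4-dimethoxybenzene | COc1ccc(Br)c([C@H](C)CCI)c1OC | intermediate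
7 | 1-propynyllithium | [Li]C#CC | starting material
8 | (R)-1-bromo-2-(hept-5-yn-2-yl)-3,4-dimethoxybenzene | COc1ccc(Br)c([C@H](C)CCC#CC)c1OC | intermediate
9 | methyl (R)-3-hydroxy-2-methylpropanoate | C[C@H](CO)C(=O)OC | starting material
10 | methyl (R)-3-[(tert-butyldiphenylsilyl)oxy]-2-methylpropanoate | C[C@H](CO[Si](c1ccccc1)(c1ccccc1)C(C)(C)C)C(=O)OC | intermediate
11 | (S)-3-[(tert-butyldiphenylsilyl)oxy]-2-methylpropan-1-ol | C[C@H](CO[Si](c1ccccc1)(c1ccccc1)C(C)(C)C)CO | intermediate
12 | (R)-3-[(tert-butyldiphenylsilyl)oxy]-2-methylpropyl 4-methylbenzenesulfonate | C[C@H](CO[Si](c1ccccc1)(c1ccccc1)C(C)(C)C)COS(=O)(=O)c1ccc(C)cc1 | intermediate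
13 | vinylmagnesium bromide | C=C[Mg]Br | starting material
14 | (S)-tert-butyl[(2-methylpent-4-en-1-yl)oxy]diphenylsilane | C=CC[C@H](C)CO[Si](c1ccccc1)(c1ccccc1)C(C)(C)C | intermediate
15 | 9-[(4S)-5-[(tert-butyldiphenylsilyl)oxy]-4-methylpentyl]-9-borabicyclo[3.3.1]nonane | B1(CCC[C@H](C)CO[Si](c3ccccc3)(c4ccccc4)C(C)(C)C)C2CCCC1CCC2 | intermediate
16 | tert-butyl{[(2S,6Z)-6-[(4R)-5,6-dimethoxy-4-methyl-3,4-dihydronaphthalen-1(2H)-ylidene]-2-methylheptyl]oxy}diphenylsilane (C4=C11 alkene, C4a cis to C12) | COc1ccc2c(c1OC)[C@H](C)CC/C2=C(\C)CCC[C@H](C)CO[Si](c3ccccc3)(c4ccccc4)C(C)(C)C | intermediate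
17 | tert-butyl{[(2S,6S)-6-[(1S,4R)-5,6-dimethoxy-4-methyl-1,2,3,4-tetrahydronaphthalen-1-yl]-2-methylheptyl]oxy}diphenylsilane | COc1ccc2c(c1OC)[C@H](C)CC[C@H]2[C@@H](C)CCC[C@H](C)CO[Si](c3ccccc3)(c4ccccc4)C(C)(C)C | intermediate
18 | C6-lithio derivative of 17 (lithium ortho to the C7 methoxy group) | [Li]c1cc2c(c(OC)c1OC)[C@H](C)CC[C@H]2[C@@H](C)CCC[C@H](C)CO[Si](c3ccccc3)(c4ccccc4)C(C)(C)C | intermediate
19 | methyl (5R,8S)-8-[(2S,6S)-7-[(tert-butyldiphenylsilyl)oxy]-6-methylheptan-2-yl]-3,4-dimethoxy-5-methyl-5,6,7,8-tetrahydronaphthalene-2-carboxylate | COC(=O)c1cc2c(c(OC)c1OC)[C@H](C)CC[C@H]2[C@@H](C)CCC[C@H](C)CO[Si](c3ccccc3)(c4ccccc4)C(C)(C)C | intermediate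
20 | methyl (5R,8S)-8-[(2S,6S)-7-[(tert-butyldiphenylsilyl)oxy]-6-methylheptan-2-yl]-3,4-dihydroxy-5-methyl-5,6,7,8-tetrahydronaphthalene-2-carboxylate | COC(=O)c1cc2c(c(O)c1O)[C@H](C)CC[C@H]2[C@@H](C)CCC[C@H](C)CO[Si](c3ccccc3)(c4ccccc4)C(C)(C)C | intermediate
21 | methyl (5R,8S)-3,4-dihydroxy-8-[(2S,6S)-7-hydroxy-6-methylheptan-2-yl]-5-methyl-5,6,7,8-tetrahydronaphthalene-2-carboxylate | COC(=O)c1cc2c(c(O)c1O)[C@H](C)CC[C@H]2[C@@H](C)CCC[C@H](C)CO | target

**Step count**

Total: 14 steps. Longest linear sequence: 10 steps (steps 1–5 and 10–14, from 1 and 2).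

**Steps most likely to fail**

Step 10. The process at risk is transmetalation of the arylpalladium with the alkylborane before the alkyne has inserted (open-chain aryl–alkyl coupling), together with β-hydride loss from the alkyl group on the crowded alkenylpalladium. The fallback sets out from 12 and 8 and comes back at 16: the alkylborane is replaced by an alkenylboronate, which cannot undergo β-hydride loss, and the extra alkene is removed afterwards. Tosylate 12 and LiC≡CH·H2NCH2CH2NH2 in DMSO would give the terminal alkyne (S)-tert-butyl[(2-methylpent-4-yn-1-yl)oxy]diphenylsilane F1. Pinacolborane with Cp2Zr(H)Cl (cat.) and Et3N would give the (E)-alkenylboronate (S,E)-tert-butyl{[2-methyl-5-(4,4,5,5-tetramethyl-1,3,2-dioxaborolan-2-yl)pent-4-en-1-yl]oxy}diphenylsilane F2. Compounds 8 and F2 with Pd(PPh3)4 and aq. K3PO4 in dioxane at 80 °C would give, by the same 6-exo-dig carbopalladation with alkenyl–alkenyl Suzuki–Miyaura termination, the diene tert-butyl{[(2S,4E,6Z)-6-[(4R)-5,6-dimethoxy-4-methyl-3,4-dihydronaphthalen-1(2H)-ylidene]-2-methylhept-4-en-1-yl]oxy}diphenylsilane F3. Diimide (2-nitrobenzenesulfonohydrazide, Et3N, CH2Cl2) would then reduce only the disubstituted C12=C13 bond and give 16.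

Step 11. The process at risk is delivery of hydrogen to the face anti to the pseudoaxial C1 methyl group (substrate bias overriding the ligand), or stalled turnover at the hindered tetrasubstituted alkene. The fallback sets out from 16 and comes back at 17: ligand control is given up for heterogeneous hydrogenation over PtO2 (H2 50 bar, EtOAc). This keeps the syn addition, and with it the C4/C11 relationship, but leaves the choice of face to the substrate. The substrate is expected to favour the unwanted face, so 17 would probably be the minor product and would have to be separated by preparative HPLC from its isomer tert-butyl{[(2S,6R)-6-[(1R,4R)-5,6-dimethoxy-4-methyl-1,2,3,4-tetrahydronaphthalen-1-yl]-2-methylheptyl]oxy}diphenylsilane F4.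

Step 13. The process at risk is attack of BBr3 at the silyl ether oxygen with conversion of the C16–O bond into a C16–Br bond, and cleavage of the methyl ester if the temperature has to be raised for the second methyl ether. The fallback sets out from 19 and comes back at 21, with the side-chain oxygen carried through the demethylation as an ester. HF·pyridine would give the alcohol methyl (5R,8S)-8-[(2S,6S)-7-hydroxy-6-methylheptan-2-yl]-3,4-dimethoxy-5-methyl-5,6,7,8-tetrahydronaphthalene-2-carboxylate F5. Ac2O, pyridine and DMAP would give the acetate methyl (5R,8S)-8-[(2S,6S)-7-acetoxy-6-methylheptan-2-yl]-3,4-dimethoxy-5-methyl-5,6,7,8-tetrahydronaphthalene-2-carboxylate F6. BBr3 (CH2Cl2, −78 → 0 °C) would give the catechol methyl (5R,8S)-8-[(2S,6S)-7-acetoxy-6-methylheptan-2-yl]-3,4-dihydroxy-5-methyl-5,6,7,8-tetrahydronaphthalene-2-carboxylate F7. K2CO3 in degassed MeOH would remove the acetate, the methyl ester being unchanged in methanol, and give 21.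

**Further compounds**

F1 | step 10 | (S)-tert-butyl[(2-methylpent-4-yn-1-yl)oxy]diphenylsilane | C#CC[C@H](C)CO[Si](c1ccccc1)(c1ccccc1)C(C)(C)C
F2 | step 10 | (S,E)-tert-butyl{[2-methyl-5-(4,4,5,5-tetramethyl-1,3,2-dioxaborolan-2-yl)pent-4-en-1-yl]oxy}diphenylsilane | CC1(C)OB(/C=C/C[C@H](C)CO[Si](c2ccccc2)(c2ccccc2)C(C)(C)C)OC1(C)C
F3 | step 10 | tert-butyl{[(2S,4E,6Z)-6-[(4R)-5,6-dimethoxy-4-methyl-3,4-dihydronaphthalen-1(2H)-ylidene]-2-methylhept-4-en-1-yl]oxy}diphenylsilane | COc1ccc2c(c1OC)[C@H](C)CC/C2=C(C)/C=C/C[C@H](C)CO[Si](c3ccccc3)(c4ccccc4)C(C)(C)C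
F4 | step 11 | tert-butyl{[(2S,6R)-6-[(1R,4R)-5,6-dimethoxy-4-methyl-1,2,3,4-tetrahydronaphthalen-1-yl]-2-methylheptyl]oxy}diphenylsilane | COc1ccc2c(c1OC)[C@H](C)CC[C@@H]2[C@H](C)CCC[C@H](C)CO[Si](c3ccccc3)(c4ccccc4)C(C)(C)C
F5 | step 13 | methyl (5R,8S)-8-[(2S,6S)-7-hydroxy-6-methylheptan-2-yl]-3,4-dimethoxy-5-methyl-5,6,7,8-tetrahydronaphthalene-2-carboxylate | COC(=O)c1cc2c(c(OC)c1OC)[C@H](C)CC[C@H]2[C@@H](C)CCC[C@H](C)CO
F6 | step 13 | methyl (5R,8S)-8-[(2S,6S)-7-acetoxy-6-methylheptan-2-yl]-3,4-dimethoxy-5-methyl-5,6,7,8-tetrahydronaphthalene-2-carboxylate | COC(=O)c1cc2c(c(OC)c1OC)[C@H](C)CC[C@H]2[C@@H](C)CCC[C@H](C)COC(C)=O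
F7 | step 13 | methyl (5R,8S)-8-[(2S,6S)-7-acetoxy-6-methylheptan-2-yl]-3,4-dihydroxy-5-methyl-5,6,7,8-tetrahydronaphthalene-2-carboxylate | COC(=O)c1cc2c(c(O)c1O)[C@H](C)CC[C@H]2[C@@H](C)CCC[C@H](C)COC(C)=O
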